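**Plan**

- Retrosynthetic cuts, in order: the five O–benzyl bonds; the O1–C2 aryl ether bond of ring C; the C2–C1' bond to ring B; the C3–O ester bond. What remains is the ring A propanal 7, the diaroyl peroxide 10 and the ring B bromide 12.
- Forward order: propanal 7 is built from phenol 1 (O-allylation, Claisen rearrangement, silylation, hydroboration, oxidation), and peroxide 10 from two molecules of acid chloride 8 and hydrogen peroxide. The C3–O bond is then made with the 4-(benzyloxy)benzoate already in place, ring B is attached at C2, and ring C is closed at O1–C2 as the only ring-forming event, followed by global debenzylation.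
- Enabling feature: C3 is an oxygen-bearing sp3 carbon between the C4 methylene on ring A and the carbinol carbon C2. With C2 at the aldehyde level, C3 is the α-carbon of an enolisable aldehyde, and its O-substituent is exactly the aroyloxy group a diaroyl peroxide can transfer.
- Stereochemistry: C3 (R) comes from the chiral amine catalyst. C2 comes from Felkin–Anh aryl addition (1S, 1,2-anti) followed by SN2 inversion in the Mitsunobu closure, which gives 2R and the 2,3-cis arrangement.

Key step: step 7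

Remark: compounds 1, 8 and 12 are taken as purchasable. The sense of induction in step 7 is assigned from the steric-shielding model of 2-substituted pyrrolidine enamines (electrophile enters anti to the trityl group), so the (R)-catalyst is specified; its antipode would be taken if the sense proved opposite.

**Route**

Step 1
Reactants: 1 3,5-bis(benzyloxy)phenol
Product: 2 1-(allyloxy)-3,5-bis(benzyloxy)benzene
Conditions: allyl bromide, K2CO3, acetone, reflux
Reagents that add atoms: allyl bromide, C=CCBr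
Why: Williamson O-allylation of the only free phenol should proceed cleanly under carbonate conditions that favour O- over C-alkylation.

Step 2
Reactants: 2 1-(allyloxy)-3,5-bis(benzyloxy)benzene
Product: 3 2-allyl-3,5-bis(benzyloxy)phenol
Conditions: PhNEt2, 190 °C
Reagents that add atoms: none
Why: Aromatic Claisen rearrangement ([3,3]-sigmatropic shift, then tautomerisation) can only deliver the allyl group to one of the two equivalent ortho positions, which fixes the 1,2,3,5 substitution pattern of ring A.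

Step 3
Reactants: 3 2-allyl-3,5-bis(benzyloxy)phenol
Product: 4 [2-allyl-3,5-bis(benzyloxy)phenoxy](tert-butyl)dimethylsilane
Conditions: TBSCl, imidazole, DMF, rt
Reagents that add atoms: tert-butyldimethylsilyl chloride, CC(C)(C)[Si](C)(C)Cl
Why: Imidazole-promoted silylation of a phenol gives an aryl silyl ether that should survive borane, oxidant, peroxide and organotitanium reagent and can later be removed by fluoride beside benzyl ethers and an ester.

Step 4
Reactants: 4 [2-allyl-3,5-bis(benzyloxy)phenoxy](tert-butyl)dimethylsilane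
Product: 6 3-[2,4-bis(benzyloxy)-6-(tert-butyldimethylsilyloxy)phenyl]propan-1-ol, via alkyl-9-BBN borane 5 (not isolated)
Conditions: 9-BBN, THF, 0 °C → rt; then NaBO3·4H2O, H2O, rt
Reagents that add atoms: sodium perborate, [Na+].[Na+].O[B-]1(O)OO[B-](O)(O)OO1
Why: Anti-Markovnikov hydroboration of the terminal alkene with 9-BBN followed by perborate oxidation should give the primary alcohol, the mild oxidant sparing the aryl silyl ether.

Step 5
Reactants: 6 3-[2,4-bis(benzyloxy)-6-(tert-butyldimethylsilyloxy)phenyl]propan-1-ol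
Product: 7 3-[2,4-bis(benzyloxy)-6-(tert-butyldimethylsilyloxy)phenyl]propanal
Conditions: Dess–Martin periodinane, CH2Cl2, rt
Reagents that add atoms: none
Why: Dess–Martin oxidation converts a primary alcohol into the aldehyde under non-basic conditions without over-oxidation or attack on the electron-rich ring.

Step 6
Reactants: 8 4-(benzyloxy)benzoyl chloride (two molecules per molecule of product; the second is entered below)
Product: 10 bis[4-(benzyloxy)benzoyl] peroxide, via 4-(benzyloxy)peroxybenzoic acid 9 (not isolated)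
Conditions: 8 (2 equiv), 30% aq H2O2 (1 equiv), NaOH (2 equiv), CH2Cl2–H2O, 0 °C
Reagents that add atoms: hydrogen peroxide, OO; 4-(benzyloxy)benzoyl chloride (second equivalent of 8), O=C(Cl)c1ccc(OCc2ccccc2)cc1
Why: In this Schotten–Baumann double acylation, hydroperoxide anion attacks a first molecule of 8 to give peroxy acid 9 (present as its anion in the basic medium), whose terminal oxygen is acylated by a second molecule of 8, which is the standard preparation of symmetrical diaroyl peroxides.

Step 7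
Reactants: 7 3-[2,4-bis(benzyloxy)-6-(tert-butyldimethylsilyloxy)phenyl]propanal; 10 bis[4-(benzyloxy)benzoyl] peroxide
Product: 11 (2R)-3-[2,4-bis(benzyloxy)-6-(tert-butyldimethylsilyloxy)phenyl]-1-oxopropan-2-yl 4-(benzyloxy)benzoate
Conditions: (R)-2-(triphenylmethyl)pyrrolidine (10 mol%), hydroquinone (10 mol%), THF, 0 °C; cold aq NaHCO3 work-up, short silica plug, used at once
Reagents that add atoms: none
Why: The secondary amine condenses with aldehyde 7 to the E-enamine, whose β-carbon attacks one peroxide oxygen of 10 in an SN2 displacement on the O–O bond with loss of 4-(benzyloxy)benzoate, and hydrolysis of the resulting iminium ion releases 11 and the catalyst. The closest known reaction type is the amine-catalysed asymmetric α-benzoyloxylation of aliphatic aldehydes, 3-arylpropanals included, with dibenzoyl peroxide; no ring is closed. The new C–O stereocentre, the future C3, is set by the catalyst: the trityl group of the (R)-pyrrolidine blocks the Si face of the enamine β-carbon, so oxygen should be delivered to the Re face to give the (R)-aldehyde. The step needs chemoselectivity for the enamine over the electron-rich ring A and over radical decomposition of the peroxide, which the much higher nucleophilicity of the enamine, the low temperature, the hydroquinone additive and the full O-protection of ring A should secure. It also needs mono-oxygenation and configurational stability, which should follow from the reluctance of the hindered α-aroyloxy aldehyde to re-form an enamine and from the cold, nearly neutral work-up with immediate use.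

Step 8
Reactants: 11 (2R)-3-[2,4-bis(benzyloxy)-6-(tert-butyldimethylsilyloxy)phenyl]-1-oxopropan-2-yl 4-(benzyloxy)benzoate; 12 4-bromo-1,2-bis(benzyloxy)benzene
Product: 15 (1S,2R)-1-[3,4-bis(benzyloxy)phenyl]-3-[2,4-bis(benzyloxy)-6-(tert-butyldimethylsilyloxy)phenyl]-1-hydroxypropan-2-yl 4-(benzyloxy)benzoate, via aryllithium 13 (not isolated), via aryltitanium triisopropoxide 14 (not isolated)
Conditions: 12, n-BuLi, THF, −78 °C; ClTi(OiPr)3, −78 → −40 °C; then 11, −78 → −30 °C; pH 7 buffer
Reagents that add atoms: none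
Why: Felkin–Anh (polar, non-chelating) addition of an aryltitanium triisopropoxide, a weakly basic reagent that attacks aldehydes in preference to esters and cannot chelate, should place the aryl group anti to the C–O bond of the α-aroyloxy substituent and so give the (1S) carbinol (1,2-anti) without enolising the aldehyde.

Step 9
Reactants: 15 (1S,2R)-1-[3,4-bis(benzyloxy)phenyl]-3-[2,4-bis(benzyloxy)-6-(tert-butyldimethylsilyloxy)phenyl]-1-hydroxypropan-2-yl 4-(benzyloxy)benzoate
Product: 16 (1S,2R)-1-[3,4-bis(benzyloxy)phenyl]-3-[2,4-bis(benzyloxy)-6-hydroxyphenyl]-1-hydroxypropan-2-yl 4-(benzyloxy)benzoate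
Conditions: Bu4NF, AcOH (1:1), THF, 0 °C
Reagents that add atoms: none
Why: Fluoride cleavage of the aryl silyl ether, buffered with acetic acid so that no free alkoxide or phenoxide is present, should free the phenol without migration of the aroyl group to the C1 hydroxyl.

Step 10
Reactants: 16 (1S,2R)-1-[3,4-bis(benzyloxy)phenyl]-3-[2,4-bis(benzyloxy)-6-hydroxyphenyl]-1-hydroxypropan-2-yl 4-(benzyloxy)benzoate
Product: 17 (2R,3R)-5,7-bis(benzyloxy)-2-[3,4-bis(benzyloxy)phenyl]-3,4-dihydro-2H-chromen-3-yl 4-(benzyloxy)benzoate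
Conditions: PPh3, DIAD, THF, 0 °C → rt
Reagents that add atoms: none
Why: Intramolecular Mitsunobu etherification, in which the phenoxide displaces the benzylic oxyphosphonium group in a 6-exo-tet SN2 closure with inversion, should turn the (1S) carbinol into C2 (R) of ring C, cis to the C3 ester.

Step 11
Reactants: 17 (2R,3R)-5,7-bis(benzyloxy)-2-[3,4-bis(benzyloxy)phenyl]-3,4-dihydro-2H-chromen-3-yl 4-(benzyloxy)benzoate
Product: 18 (2R,3R)-2-(3,4-dihydroxyphenyl)-5,7-dihydroxy-3,4-dihydro-2H-chromen-3-yl 4-hydroxybenzoate (epicatechin 3-O-p-hydroxybenzoate)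
Conditions: H2 (1 atm), Pd(OH)2/C, THF–MeOH, rt
Reagents that add atoms: none
Why: Catalytic hydrogenolysis should remove all five benzyl ethers under neutral conditions that leave the aryl ester, the C2–O1 bond and both stereocentres untouched.

**Compound list**

1 | 3,5-bis(benzyloxy)phenol | Oc1cc(OCc2ccccc2)cc(OCc2ccccc2)c1 | starting material
2 | 1-(allyloxy)-3,5-bis(benzyloxy)benzene | C=CCOc1cc(OCc2ccccc2)cc(OCc2ccccc2)c1 | intermediate
3 | 2-allyl-3,5-bis(benzyloxy)phenol | C=CCc1c(O)cc(OCc2ccccc2)cc1OCc1ccccc1 | intermediate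
4 | [2-allyl-3,5-bis(benzyloxy)phenoxy](tert-butyl)dimethylsilane | C=CCc1c(O[Si](C)(C)C(C)(C)C)cc(OCc2ccccc2)cc1OCc1ccccc1 | intermediate
5 | 9-{3-[2,4-bis(benzyloxy)-6-(tert-butyldimethylsilyloxy)phenyl]propyl}-9-borabicyclo[3.3.1]nonane | C1CCC2CCCC1B2CCCc1c(O[Si](C)(C)C(C)(C)C)cc(OCc2ccccc2)cc1OCc1ccccc1 | intermediate
6 | 3-[2,4-bis(benzyloxy)-6-(tert-butyldimethylsilyloxy)phenyl]propan-1-ol | OCCCc1c(O[Si](C)(C)C(C)(C)C)cc(OCc2ccccc2)cc1OCc1ccccc1 | intermediate
7 | 3-[2,4-bis(benzyloxy)-6-(tert-butyldimethylsilyloxy)phenyl]propanal | O=CCCc1c(O[Si](C)(C)C(C)(C)C)cc(OCc2ccccc2)cc1OCc1ccccc1 | intermediate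
8 | 4-(benzyloxy)benzoyl chloride | O=C(Cl)c1ccc(OCc2ccccc2)cc1 | starting material
9 | 4-(benzyloxy)peroxybenzoic acid | O=C(OO)c1ccc(OCc2ccccc2)cc1 | intermediate
10 | bis[4-(benzyloxy)benzoyl] peroxide | O=C(OOC(=O)c1ccc(OCc2ccccc2)cc1)c1ccc(OCc2ccccc2)cc1 | intermediate
11 | (2R)-3-[2,4-bis(benzyloxy)-6-(tert-butyldimethylsilyloxy)phenyl]-1-oxopropan-2-yl 4-(benzyloxy)benzoate | O=C(O[C@@H](C=O)Cc1c(O[Si](C)(C)C(C)(C)C)cc(OCc2ccccc2)cc1OCc1ccccc1)c1ccc(OCc2ccccc2)cc1 | intermediate
12 | 4-bromo-1,2-bis(benzyloxy)benzene | Brc1ccc(OCc2ccccc2)c(OCc2ccccc2)c1 | starting material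
13 | [3,4-bis(benzyloxy)phenyl]lithium | [Li]c1ccc(OCc2ccccc2)c(OCc2ccccc2)c1 | intermediate
14 | [3,4-bis(benzyloxy)phenyl]tri(propan-2-yloxy)titanium | CC(C)O[Ti](OC(C)C)(OC(C)C)c1ccc(OCc2ccccc2)c(OCc2ccccc2)c1 | intermediate
15 | (1S,2R)-1-[3,4-bis(benzyloxy)phenyl]-3-[2,4-bis(benzyloxy)-6-(tert-butyldimethylsilyloxy)phenyl]-1-hydroxypropan-2-yl 4-(benzyloxy)benzoate | O=C(O[C@@H]([C@@H](O)c1ccc(OCc2ccccc2)c(OCc2ccccc2)c1)Cc1c(O[Si](C)(C)C(C)(C)C)cc(OCc2ccccc2)cc1OCc1ccccc1)c1ccc(OCc2ccccc2)cc1 | intermediate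
16 | (1S,2R)-1-[3,4-bis(benzyloxy)phenyl]-3-[2,4-bis(benzyloxy)-6-hydroxyphenyl]-1-hydroxypropan-2-yl 4-(benzyloxy)benzoate | O=C(O[C@@H]([C@@H](O)c1ccc(OCc2ccccc2)c(OCc2ccccc2)c1)Cc1c(O)cc(OCc2ccccc2)cc1OCc1ccccc1)c1ccc(OCc2ccccc2)cc1 | intermediate
17 | (2R,3R)-5,7-bis(benzyloxy)-2-[3,4-bis(benzyloxy)phenyl]-3,4-dihydro-2H-chromen-3-yl 4-(benzyloxy)benzoate | O=C(O[C@@H]1Cc2c(OCc3ccccc3)cc(OCc3ccccc3)cc2O[C@@H]1c1ccc(OCc2ccccc2)c(OCc2ccccc2)c1)c1ccc(OCc2ccccc2)cc1 | intermediate
18 | (2R,3R)-2-(3,4-dihydroxyphenyl)-5,7-dihydroxy-3,4-dihydro-2H-chromen-3-yl 4-hydroxybenzoate | O=C(O[C@@H]1Cc2c(O)cc(O)cc2O[C@@H]1c1ccc(O)c(O)c1)c1ccc(O)cc1 | target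

**Step count**

Total: 11 steps. Longest linear sequence: 10 steps (steps 1–5 and 7–11, from phenol 1).

**Steps most likely to fail**

Step 10. The activated benzylic oxyphosphonium sits on a carbon carrying a para-alkoxyaryl group and next to an ester. It may ionise, or be captured by the ester carbonyl as an acyloxonium ion, faster than the phenoxide closes the ring. Inversion would then be lost and the 2,3-cis relationship eroded. The fallback sets out from 16 and comes back at 17. The participating ester is removed with NaOMe in MeOH–THF to give (1S,2R)-1-[3,4-bis(benzyloxy)phenyl]-3-[2,4-bis(benzyloxy)-6-hydroxyphenyl]propane-1,2-diol F1. The Mitsunobu closure (PPh3, DIAD, THF) is then run on this triol, where the benzylic hydroxyl should be activated preferentially and displaced with inversion. This should give (2R,3R)-5,7-bis(benzyloxy)-2-[3,4-bis(benzyloxy)phenyl]-3,4-dihydro-2H-chromen-3-ol F2. Acylation of its C3 hydroxyl with acid chloride 8 (DMAP, pyridine, CH2Cl2) returns to 17.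

Step 8. Facial selectivity in the aryl transfer may be poor, and the aroyl group may migrate to the newly formed alkoxide if the mixture warms before the quench. The fallback sets out from crude 15 (as a mixture of C1 epimers) and comes back at 15. Dess–Martin oxidation converges both epimers on the ketone (2R)-1-[3,4-bis(benzyloxy)phenyl]-3-[2,4-bis(benzyloxy)-6-(tert-butyldimethylsilyloxy)phenyl]-1-oxopropan-2-yl 4-(benzyloxy)benzoate F3. Corey–Bakshi–Shibata reduction with (S)-2-methyl-CBS-oxazaborolidine and BH3·SMe2 at low temperature then sets C1 under reagent control; with the aryl group as the large substituent it should return the (1S) alcohol 15.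

Step 7. Oxygen transfer from the electron-rich peroxide may be slow, letting oxidation of ring A or of the catalyst nitrogen compete, and enolisation of the product during handling may erode its enantiomeric purity. The fallback sets out from 7 and comes back at 11, placing the C3 oxygen by a different electrophile and adding the ester afterwards. L-Proline-catalysed α-aminoxylation of 7 with nitrosobenzene (DMSO, 0 °C) should give (2R)-3-[2,4-bis(benzyloxy)-6-(tert-butyldimethylsilyloxy)phenyl]-2-[(phenylamino)oxy]propanal F4. Reduction in the same flask with NaBH4 gives (2R)-3-[2,4-bis(benzyloxy)-6-(tert-butyldimethylsilyloxy)phenyl]-2-[(phenylamino)oxy]propan-1-ol F5. N–O cleavage with Zn in AcOH–THF then gives (2R)-3-[2,4-bis(benzyloxy)-6-(tert-butyldimethylsilyloxy)phenyl]propane-1,2-diol F6. Selective silylation of the primary hydroxyl (TESCl, imidazole, CH2Cl2, −78 °C) gives (2R)-1-[2,4-bis(benzyloxy)-6-(tert-butyldimethylsilyloxy)phenyl]-3-[(triethylsilyl)oxy]propan-2-ol F7. Acylation with 8 (pyridine, DMAP) gives (2R)-1-[2,4-bis(benzyloxy)-6-(tert-butyldimethylsilyloxy)phenyl]-3-[(triethylsilyl)oxy]propan-2-yl 4-(benzyloxy)benzoate F8. Removal of the alkyl silyl ether (PPTS, MeOH–CH2Cl2, 0 °C; the aryl silyl ether should remain) gives (2R)-1-[2,4-bis(benzyloxy)-6-(tert-butyldimethylsilyloxy)phenyl]-3-hydroxypropan-2-yl 4-(benzyloxy)benzoate F9. Dess–Martin oxidation of F9 returns to 11.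

**Further compounds**

F1 | step 10 | (1S,2R)-1-[3,4-bis(benzyloxy)phenyl]-3-[2,4-bis(benzyloxy)-6-hydroxyphenyl]propane-1,2-diol | O[C@@H]([C@@H](O)c1ccc(OCc2ccccc2)c(OCc2ccccc2)c1)Cc1c(O)cc(OCc2ccccc2)cc1OCc1ccccc1
F2 | step 10 | (2R,3R)-5,7-bis(benzyloxy)-2-[3,4-bis(benzyloxy)phenyl]-3,4-dihydro-2H-chromen-3-ol | O[C@@H]1Cc2c(OCc3ccccc3)cc(OCc3ccccc3)cc2O[C@@H]1c1ccc(OCc2ccccc2)c(OCc2ccccc2)c1
F3 | step 8 | (2R)-1-[3,4-bis(benzyloxy)phenyl]-3-[2,4-bis(benzyloxy)-6-(tert-butyldimethylsilyloxy)phenyl]-1-oxopropan-2-yl 4-(benzyloxy)benzoate | O=C(O[C@@H](C(=O)c1ccc(OCc2ccccc2)c(OCc2ccccc2)c1)Cc1c(O[Si](C)(C)C(C)(C)C)cc(OCc2ccccc2)cc1OCc1ccccc1)c1ccc(OCc2ccccc2)cc1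
F4 | step 7 | (2R)-3-[2,4-bis(benzyloxy)-6-(tert-butyldimethylsilyloxy)phenyl]-2-[(phenylamino)oxy]propanal | c1ccccc1NO[C@@H](C=O)Cc1c(O[Si](C)(C)C(C)(C)C)cc(OCc2ccccc2)cc1OCc1ccccc1
F5 | step 7 | (2R)-3-[2,4-bis(benzyloxy)-6-(tert-butyldimethylsilyloxy)phenyl]-2-[(phenylamino)oxy]propan-1-ol | c1ccccc1NO[C@@H](CO)Cc1c(O[Si](C)(C)C(C)(C)C)cc(OCc2ccccc2)cc1OCc1ccccc1
F6 | step 7 | (2R)-3-[2,4-bis(benzyloxy)-6-(tert-butyldimethylsilyloxy)phenyl]propane-1,2-diol | O[C@@H](CO)Cc1c(O[Si](C)(C)C(C)(C)C)cc(OCc2ccccc2)cc1OCc1ccccc1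
F7 | step 7 | (2R)-1-[2,4-bis(benzyloxy)-6-(tert-butyldimethylsilyloxy)phenyl]-3-[(triethylsilyl)oxy]propan-2-ol | O[C@@H](CO[Si](CC)(CC)CC)Cc1c(O[Si](C)(C)C(C)(C)C)cc(OCc2ccccc2)cc1OCc1ccccc1
F8 | step 7 | (2R)-1-[2,4-bis(benzyloxy)-6-(tert-butyldimethylsilyloxy)phenyl]-3-[(triethylsilyl)oxy]propan-2-yl 4-(benzyloxy)benzoate | O=C(O[C@@H](CO[Si](CC)(CC)CC)Cc1c(O[Si](C)(C)C(C)(C)C)cc(OCc2ccccc2)cc1OCc1ccccc1)c1ccc(OCc2ccccc2)cc1
F9 | step 7 | (2R)-1-[2,4-bis(benzyloxy)-6-(tert-butyldimethylsilyloxy)phenyl]-3-hydroxypropan-2-yl 4-(benzyloxy)benzoate | O=C(O[C@@H](CO)Cc1c(O[Si](C)(C)C(C)(C)C)cc(OCc2ccccc2)cc1OCc1ccccc1)c1ccc(OCc2ccccc2)cc1
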